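**Retrosynthetic overview**

1. Feature: in the oxolane ring (O1, C2 aryl, C3, C4 benzyl, C5) with the hydroxymethyl arm C9 on C3, the carbons C2–C3–C9 map onto C3–C4–C5 of methyl 2-furoate, and C4–C5 onto the carbene carbon and the carbonyl carbon of ethyl diazoacetate.
2. 21 ⇒ silylated cis-benzyl lactone 18 (C5 still C=O) ⇒ benzylidene lactone 17 ⇒ lactone 12 + veratraldehyde 13 (C4–CH2Ar bond by aldol condensation; C4 set by hydrogenation anti to the arm).
3. 12 ⇒ lactone aldehyde 10 ⇒ carbinol 7: loss of the oxalate, retro-aldol cleavage of the temporary cyclopropane bond C9–C4, lactonisation of the C2 hydroxyl onto the C5 ester.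
4. 7 ⇒ cyclopropanecarbaldehyde 5 + boronic acid 6 (C2–aryl bond, Felkin–Anh); 5 ⇒ bicycle 3 by ozonolysis of the enol-ether double bond.
5. 3 ⇒ furoate 1 + diazo ester 2 by enantioselective cyclopropanation; ring order: cyclopropane (step 1, temporary), then the five-membered O-heterocycle as a γ-lactone (step 4), deoxygenated to the oxolane in steps 10–11.

Key step: step 1

Assumption: the (S,S)-isopropyl bis(oxazoline) ligand is taken to give the (1S,5S,6S) enantiomer of 3, whose C5 has the configuration needed for C3 of the target; if the sense of induction is the opposite, the (R,R) ligand is used and nothing else changes.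

**Route**

Step 1
Reactants: 1 methyl furan-2-carboxylate; 2 ethyl diazoacetate
Product: 3 6-ethyl 3-methyl (1S,5S,6S)-2-oxabicyclo[3.1.0]hex-3-ene-3,6-dicarboxylate (ester on C6 exo)
Conditions: Cu(OTf)2 (1 mol%), (S,S)-2,2'-isopropylidenebis(4-isopropyl-2-oxazoline) (1.2 mol%), PhNHNH2 (1 mol%), CH2Cl2, 0 °C, slow addition of 2; recrystallisation
Reagents that add atoms: none
Why: Phenylhydrazine reduces divalent copper in Cu(OTf)2 to the monovalent copper–bis(oxazoline) complex, which takes up 2 with loss of N2 to give an electrophilic copper carbene that adds across the C4=C5 bond of 1 in a concerted, asynchronous (2+1) step. The closest known reaction type is the asymmetric copper–bis(oxazoline) cyclopropanation of furan-2-carboxylates with diazoacetates, which is established for this pair of partners. The three-membered ring is closed by suprafacial carbene transfer onto the alkene, so the cis fusion to the dihydrofuran is obligatory and both new skeletal bonds (target C3–C4 and the sacrificial C9–C4) form in one event. The C2-symmetric ligand selects the furan face and thereby fixes C1 and C5 (C5 becomes C3 of the target), and C6 is set exo because the carbene ester turns away from the furan ring during the approach. The step needs regioselectivity, mono-addition and enantioselectivity: the ester of 1 deactivates and shields the C2=C3 bond, the push–pull enol-ether double bond left in 3 is too electron-poor for a second carbene transfer, slow addition of 2 suppresses carbene dimerisation, and crystallisation of 3 should raise the enantiomeric purity further.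

Step 2
Reactants: 3 6-ethyl 3-methyl (1S,5S,6S)-2-oxabicyclo[3.1.0]hex-3-ene-3,6-dicarboxylate
Product: 5 ethyl (1S,2S,3S)-2-formyl-3-[(2-methoxy-2-oxoacetyl)oxy]cyclopropane-1-carboxylate, via secondary ozonide 4 (not isolated)
Conditions: O3, CH2Cl2, −78 °C; Me2S, −78 °C to rt
Reagents that add atoms: ozone, O=[O+][O-]
Why: Ozonolysis (Criegee mechanism) cleaves the only C=C bond, turning the former furoate C3 into the formyl group and the ester-bearing carbon into a methyl oxalyl ester that masks the cyclopropanol; no stereocentre is touched.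

Step 3
Reactants: 5 ethyl (1S,2S,3S)-2-formyl-3-[(2-methoxy-2-oxoacetyl)oxy]cyclopropane-1-carboxylate; 6 3,4,5-trimethoxyphenylboronic acid
Product: 7 ethyl (1S,2R,3S)-2-[(R)-hydroxy(3,4,5-trimethoxyphenyl)methyl]-3-[(2-methoxy-2-oxoacetyl)oxy]cyclopropane-1-carboxylate
Conditions: 6 (2 equiv), Rh(acac)(coe)2 (3 mol%), tBu3P (3 mol%), DME/H2O 5:1, rt; chromatographic removal of the minor carbinol epimer
Reagents that add atoms: none
Why: Rhodium-catalysed 1,2-addition of an arylboronic acid to an aldehyde (transmetalation to an aryl complex of monovalent rhodium, carbonyl insertion, protonolysis) runs at neutral pH, which should leave the oxalate in place, and the new carbinol centre (R, later C2) follows Felkin–Anh control, the aryl group entering anti to the ring carbon that carries the cis oxalate with the other ring carbon inside and H outside.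

Step 4
Reactants: 7 ethyl (1S,2R,3S)-2-[(R)-hydroxy(3,4,5-trimethoxyphenyl)methyl]-3-[(2-methoxy-2-oxoacetyl)oxy]cyclopropane-1-carboxylate
Product: 10 (2R,3R)-5-oxo-2-(3,4,5-trimethoxyphenyl)oxolane-3-carbaldehyde, via cyclopropanol 8 (not isolated), via hydroxy aldehyde ester 9 (not isolated)
Conditions: Ba(OH)2·8H2O (0.55 equiv), MeOH, 0 °C
Reagents that add atoms: none
Why: Cleavage of the oxalate frees a donor–acceptor cyclopropanol whose alkoxide opens by retro-aldol fragmentation of the bond to the ester-bearing carbon (the sacrificial C9–C4 bond), and the benzylic hydroxyl of the resulting γ-hydroxy ester lactonises (5-exo-trig) to the trans lactone, both stereocentres being carried over unchanged.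

Step 5
Reactants: 10 (2R,3R)-5-oxo-2-(3,4,5-trimethoxyphenyl)oxolane-3-carbaldehyde
Product: 11 (4S,5R)-4-(hydroxymethyl)-5-(3,4,5-trimethoxyphenyl)oxolan-2-one
Conditions: NaBH4, MeOH/THF, −40 °C, 20 min; AcOH quench
Reagents that add atoms: none
Why: Chemoselective borohydride reduction of the aldehyde beside the lactone; the cold, short reaction and the acidic quench are chosen so that the new primary alkoxide neither epimerises C4 nor translactonises.

Step 6
Reactants: 11 (4S,5R)-4-(hydroxymethyl)-5-(3,4,5-trimethoxyphenyl)oxolan-2-one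
Product: 12 (4S,5R)-4-{[(tert-butyldiphenylsilyl)oxy]methyl}-5-(3,4,5-trimethoxyphenyl)oxolan-2-one
Conditions: TBDPSCl, imidazole, CH2Cl2, 0 °C to rt
Reagents that add atoms: tert-butyl(chloro)diphenylsilane, CC(C)(C)[Si](Cl)(c1ccccc1)c1ccccc1
Why: Standard silylation of a primary alcohol; the bulky silyl ether blocks translactonisation, should survive the enolate, hydrogenation, hydride and Lewis-acid steps, and enlarges the group that shields one face of the α-carbon.

Step 7
Reactants: 12 (4S,5R)-4-{[(tert-butyldiphenylsilyl)oxy]methyl}-5-(3,4,5-trimethoxyphenyl)oxolan-2-one; 13 3,4-dimethoxybenzaldehyde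
Product: 15 (4S,5R)-4-{[(tert-butyldiphenylsilyl)oxy]methyl}-3-[(3,4-dimethoxyphenyl)(hydroxy)methyl]-5-(3,4,5-trimethoxyphenyl)oxolan-2-one (epimer mixture at C3 plus carbinol carbon), via lithium enolate 14 (not isolated)
Conditions: LiN(iPr)2, THF, −78 °C; 13, −78 °C; AcOH quench
Reagents that add atoms: none
Why: Aldol addition of the lactone lithium enolate to a non-enolisable aromatic aldehyde; the two new stereocentres need no control because both are erased in steps 8 and 9.

Step 8
Reactants: 15 (4S,5R)-4-{[(tert-butyldiphenylsilyl)oxy]methyl}-3-[(3,4-dimethoxyphenyl)(hydroxy)methyl]-5-(3,4,5-trimethoxyphenyl)oxolan-2-one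
Product: 17 (3E,4S,5R)-4-{[(tert-butyldiphenylsilyl)oxy]methyl}-3-(3,4-dimethoxybenzylidene)-5-(3,4,5-trimethoxyphenyl)oxolan-2-one, via mesylate 16 (not isolated)
Conditions: MsCl, Et3N, CH2Cl2, 0 °C; DBU, 0 °C to rt
Reagents that add atoms: none
Why: Mesylation and E1cB elimination give the aryl-conjugated exocyclic alkene, expected as the (E) isomer; the alkene geometry has no bearing on step 9 because the exocyclic carbon becomes a CH2 group.

Step 9
Reactants: 17 (3E,4S,5R)-4-{[(tert-butyldiphenylsilyl)oxy]methyl}-3-(3,4-dimethoxybenzylidene)-5-(3,4,5-trimethoxyphenyl)oxolan-2-one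
Product: 18 (3S,4S,5R)-4-{[(tert-butyldiphenylsilyl)oxy]methyl}-3-(3,4-dimethoxybenzyl)-5-(3,4,5-trimethoxyphenyl)oxolan-2-one
Conditions: H2 (1 atm), 10% Pd/C, Ph2S (0.01 equiv), EtOAc, rt
Reagents that add atoms: none
Why: Heterogeneous syn hydrogenation of an α-alkylidene lactone from the face opposite the adjacent silyloxymethyl group, which allylic 1,3-strain with the benzylidene aryl pushes pseudo-axial, delivers H to C3 anti to the arm and so sets the 3,4-cis relationship (target C4), while the sulfide-moderated catalyst is meant to spare the benzylic lactone C–O bond.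

Step 10
Reactants: 18 (3S,4S,5R)-4-{[(tert-butyldiphenylsilyl)oxy]methyl}-3-(3,4-dimethoxybenzyl)-5-(3,4,5-trimethoxyphenyl)oxolan-2-one
Product: 19 (3S,4S,5R)-4-{[(tert-butyldiphenylsilyl)oxy]methyl}-3-(3,4-dimethoxybenzyl)-5-(3,4,5-trimethoxyphenyl)oxolan-2-ol (anomer mixture)
Conditions: iBu2AlH (1.2 equiv), CH2Cl2, −78 °C; aq. potassium sodium tartrate
Reagents that add atoms: none
Why: Partial reduction of a γ-lactone to the lactol through the tetrahedral aluminium hemiacetal, which is stable at −78 °C; the α-centre should not be enolised at this temperature.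

Step 11
Reactants: 19 (3S,4S,5R)-4-{[(tert-butyldiphenylsilyl)oxy]methyl}-3-(3,4-dimethoxybenzyl)-5-(3,4,5-trimethoxyphenyl)oxolan-2-ol
Product: 20 tert-butyl{[(2R,3S,4S)-4-(3,4-dimethoxybenzyl)-2-(3,4,5-trimethoxyphenyl)oxolan-3-yl]methoxy}diphenylsilane
Conditions: Et3SiH (3 equiv), BF3·OEt2 (1.5 equiv), CH2Cl2, −78 °C
Reagents that add atoms: none
Why: Ionic hydrogenation of the lactol (oxocarbenium ion formation and hydride transfer from the silane) turns the anomeric carbon into the C5 methylene without creating a stereocentre, and at −78 °C the excess silane should trap the cation before the benzylic C2–O bond ionises or the cation loses its α-proton.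

Step 12
Reactants: 20 tert-butyl{[(2R,3S,4S)-4-(3,4-dimethoxybenzyl)-2-(3,4,5-trimethoxyphenyl)oxolan-3-yl]methoxy}diphenylsilane
Product: 21 [(2R,3S,4S)-4-(3,4-dimethoxybenzyl)-2-(3,4,5-trimethoxyphenyl)oxolan-3-yl]methanol (CNP0107562.1)
Conditions: Bu4NF, THF, 0 °C to rt
Reagents that add atoms: none
Why: Fluoride-mediated cleavage of the silyl ether; nothing else in the molecule responds to fluoride and no stereocentre is at risk.

**Compound list**

1 | methyl furan-2-carboxylate | COC(=O)c1ccco1 | starting material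
2 | ethyl diazoacetate | CCOC(=O)C=[N+]=[N-] | starting material
3 | 6-ethyl 3-methyl (1S,5S,6S)-2-oxabicyclo[3.1.0]hex-3-ene-3,6-dicarboxylate | COC(=O)C1=C[C@H]2[C@H](C(=O)OCC)[C@H]2O1 | intermediate
4 | secondary ozonide of 3 (1,2,4-trioxolane across the former C3=C4 bond; ozonide carbons undefined) | COC(=O)C12OOC(O1)[C@H]1[C@H](C(=O)OCC)[C@H]1O2 | intermediate (not isolated)
5 | ethyl (1S,2S,3S)-2-formyl-3-[(2-methoxy-2-oxoacetyl)oxy]cyclopropane-1-carboxylate | O=C[C@H]1[C@H](C(=O)OCC)[C@H]1OC(=O)C(=O)OC | intermediate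
6 | 3,4,5-trimethoxyphenylboronic acid | COc1cc(B(O)O)cc(OC)c1OC | starting material
7 | ethyl (1S,2R,3S)-2-[(R)-hydroxy(3,4,5-trimethoxyphenyl)methyl]-3-[(2-methoxy-2-oxoacetyl)oxy]cyclopropane-1-carboxylate | COc1cc(cc(OC)c1OC)[C@H](O)[C@H]1[C@H](C(=O)OCC)[C@H]1OC(=O)C(=O)OC | intermediate
8 | ethyl (1S,2S,3S)-2-hydroxy-3-[(R)-hydroxy(3,4,5-trimethoxyphenyl)methyl]cyclopropane-1-carboxylate | COc1cc(cc(OC)c1OC)[C@H](O)[C@H]1[C@H](C(=O)OCC)[C@H]1O | intermediate (not isolated)
9 | ethyl (3R,4R)-3-formyl-4-hydroxy-4-(3,4,5-trimethoxyphenyl)butanoate | COc1cc(cc(OC)c1OC)[C@H](O)[C@H](C=O)CC(=O)OCC | intermediate (not isolated)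
10 | (2R,3R)-5-oxo-2-(3,4,5-trimethoxyphenyl)oxolane-3-carbaldehyde | O=C1O[C@@H](c2cc(OC)c(OC)c(OC)c2)[C@H](C=O)C1 | intermediate
11 | (4S,5R)-4-(hydroxymethyl)-5-(3,4,5-trimethoxyphenyl)oxolan-2-one | O=C1O[C@@H](c2cc(OC)c(OC)c(OC)c2)[C@H](CO)C1 | intermediate
12 | (4S,5R)-4-{[(tert-butyldiphenylsilyl)oxy]methyl}-5-(3,4,5-trimethoxyphenyl)oxolan-2-one | O=C1O[C@@H](c2cc(OC)c(OC)c(OC)c2)[C@H](CO[Si](c2ccccc2)(c2ccccc2)C(C)(C)C)C1 | intermediate
13 | 3,4-dimethoxybenzaldehyde (veratraldehyde) | COc1ccc(C=O)cc1OC | starting material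
14 | lithium enolate of 12 | [Li]OC1=C[C@@H](CO[Si](c2ccccc2)(c2ccccc2)C(C)(C)C)[C@H](c2cc(OC)c(OC)c(OC)c2)O1 | intermediate (not isolated)
15 | (4S,5R)-4-{[(tert-butyldiphenylsilyl)oxy]methyl}-3-[(3,4-dimethoxyphenyl)(hydroxy)methyl]-5-(3,4,5-trimethoxyphenyl)oxolan-2-one, epimer mixture | O=C1O[C@@H](c2cc(OC)c(OC)c(OC)c2)[C@H](CO[Si](c2ccccc2)(c2ccccc2)C(C)(C)C)C1C(O)c1ccc(OC)c(OC)c1 | intermediate
16 | methanesulfonate of 15 | O=C1O[C@@H](c2cc(OC)c(OC)c(OC)c2)[C@H](CO[Si](c2ccccc2)(c2ccccc2)C(C)(C)C)C1C(OS(C)(=O)=O)c1ccc(OC)c(OC)c1 | intermediate (not isolated)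
17 | (3E,4S,5R)-4-{[(tert-butyldiphenylsilyl)oxy]methyl}-3-(3,4-dimethoxybenzylidene)-5-(3,4,5-trimethoxyphenyl)oxolan-2-one | O=C1O[C@@H](c2cc(OC)c(OC)c(OC)c2)[C@H](CO[Si](c2ccccc2)(c2ccccc2)C(C)(C)C)/C1=C\c1ccc(OC)c(OC)c1 | intermediate
18 | (3S,4S,5R)-4-{[(tert-butyldiphenylsilyl)oxy]methyl}-3-(3,4-dimethoxybenzyl)-5-(3,4,5-trimethoxyphenyl)oxolan-2-one | O=C1O[C@@H](c2cc(OC)c(OC)c(OC)c2)[C@H](CO[Si](c2ccccc2)(c2ccccc2)C(C)(C)C)[C@@H]1Cc1ccc(OC)c(OC)c1 | intermediate
19 | (3S,4S,5R)-4-{[(tert-butyldiphenylsilyl)oxy]methyl}-3-(3,4-dimethoxybenzyl)-5-(3,4,5-trimethoxyphenyl)oxolan-2-ol, anomer mixture | OC1O[C@@H](c2cc(OC)c(OC)c(OC)c2)[C@H](CO[Si](c2ccccc2)(c2ccccc2)C(C)(C)C)[C@@H]1Cc1ccc(OC)c(OC)c1 | intermediate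
20 | tert-butyl{[(2R,3S,4S)-4-(3,4-dimethoxybenzyl)-2-(3,4,5-trimethoxyphenyl)oxolan-3-yl]methoxy}diphenylsilane | C1O[C@@H](c2cc(OC)c(OC)c(OC)c2)[C@H](CO[Si](c2ccccc2)(c2ccccc2)C(C)(C)C)[C@@H]1Cc1ccc(OC)c(OC)c1 | intermediate
21 | [(2R,3S,4S)-4-(3,4-dimethoxybenzyl)-2-(3,4,5-trimethoxyphenyl)oxolan-3-yl]methanol | COc1ccc(C[C@@H]2CO[C@@H](c3cc(OC)c(OC)c(OC)c3)[C@@H]2CO)cc1OC | target

**Step count**

Total: 12 steps. Longest linear sequence: 12 steps (1 and 2 to 21).

**Steps most likely to fail**

Step 3. The oxalate may hydrolyse in the aqueous medium before the C–C bond forms, which would open the unprotected cyclopropanol. The facial selectivity of the aryl–rhodium insertion may also be modest. A wrong-face adduct that is not removed would, after step 4 and base epimerisation, end as the enantiomer of 10 and erode the enantiomeric purity. The fallback sets out from 5 and uses an anhydrous, stoichiometric organotitanium reagent instead of aqueous rhodium–boron catalysis. Commercial 5-bromo-1,2,3-trimethoxybenzene is treated with n-BuLi in THF at −78 °C to give (3,4,5-trimethoxyphenyl)lithium F1. Transmetalation with ClTi(OiPr)3 gives triisopropoxy(3,4,5-trimethoxyphenyl)titanium F2. F2 is added to 5 at −78 to −30 °C; reagents of this type add to aldehydes and leave esters alone, and as non-chelating nucleophiles they should follow the same Felkin–Anh sense. The fallback comes back to the route at 7.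

Step 9. The aryl group on C5 lies on the face from which hydrogen must come and may weaken the facial bias set by the arm. The benzylic lactone C–O bond may also be hydrogenolysed. The fallback sets out from 12 and sets C3 by enolate chemistry instead of hydrogenation. Enolate 14 is alkylated with 3,4-dimethoxybenzyl bromide (THF, DMPU, −78 °C) anti to the arm, to give the trans lactone (3R,4S,5R)-4-{[(tert-butyldiphenylsilyl)oxy]methyl}-3-(3,4-dimethoxybenzyl)-5-(3,4,5-trimethoxyphenyl)oxolan-2-one F3. F3 is deprotonated with LiN(iPr)2 at −78 °C to the lithium enolate of F3, F4. F4 is protonated kinetically at −78 °C with the bulky 2,6-di-tert-butyl-4-methylphenol, again anti to the arm, which inverts C3 to the cis arrangement. The fallback comes back to the route at 18 and makes steps 7 to 9 unnecessary.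

Step 11. The Lewis acid may ionise the benzylic C2–O bond (epimerisation or reductive ring opening). The oxocarbenium ion may lose its α-proton, which would scramble C4 towards the more stable trans arrangement. The silyl ether may be partly lost. The fallback sets out from 18 and closes the ether by substitution at the primary carbon, so that neither C2 nor C4 passes through a cation. LiBH4 in THF reduces the lactone to (1R,2S,3S)-2-{[(tert-butyldiphenylsilyl)oxy]methyl}-3-(3,4-dimethoxybenzyl)-1-(3,4,5-trimethoxyphenyl)butane-1,4-diol F5. TsCl in pyridine at 0 °C sulfonylates the primary hydroxyl selectively to give the 4-O-(4-methylbenzenesulfonate) of F5, F6. NaH in THF then closes the ring by an intramolecular Williamson reaction (5-exo-tet), in which the benzylic oxygen is the nucleophile and C2 is retained. The fallback comes back to the route at 20 and replaces steps 10 and 11.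

**Further compounds**

F1 | step 3 | (3,4,5-trimethoxyphenyl)lithium | [Li]c1cc(OC)c(OC)c(OC)c1
F2 | step 3 | triisopropoxy(3,4,5-trimethoxyphenyl)titanium | CC(C)O[Ti](OC(C)C)(OC(C)C)c1cc(OC)c(OC)c(OC)c1
F3 | step 9 | (3R,4S,5R)-4-{[(tert-butyldiphenylsilyl)oxy]methyl}-3-(3,4-dimethoxybenzyl)-5-(3,4,5-trimethoxyphenyl)oxolan-2-one | O=C1O[C@@H](c2cc(OC)c(OC)c(OC)c2)[C@H](CO[Si](c2ccccc2)(c2ccccc2)C(C)(C)C)[C@H]1Cc1ccc(OC)c(OC)c1
F4 | step 9 | lithium enolate of F3 | [Li]OC1=C(Cc2ccc(OC)c(OC)c2)[C@@H](CO[Si](c2ccccc2)(c2ccccc2)C(C)(C)C)[C@H](c2cc(OC)c(OC)c(OC)c2)O1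
F5 | step 11 | (1R,2S,3S)-2-{[(tert-butyldiphenylsilyl)oxy]methyl}-3-(3,4-dimethoxybenzyl)-1-(3,4,5-trimethoxyphenyl)butane-1,4-diol | O[C@@H](c1cc(OC)c(OC)c(OC)c1)[C@H](CO[Si](c1ccccc1)(c1ccccc1)C(C)(C)C)[C@@H](CO)Cc1ccc(OC)c(OC)c1
F6 | step 11 | 4-O-(4-methylbenzenesulfonate) of F5 | O[C@@H](c1cc(OC)c(OC)c(OC)c1)[C@H](CO[Si](c1ccccc1)(c1ccccc1)C(C)(C)C)[C@@H](COS(=O)(=O)c1ccc(C)cc1)Cc1ccc(OC)c(OC)c1
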